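A ratio carried my reckoning: how much left-handed product a mole of partner charged gave before the flask stalled. The flasks and questions were these.

| setting | larch | alder | flask |
|---|---|---|---|
| left-handed substrate | 0.30 M | 0.30 M | 0.30 M |
| right-handed substrate | 0.30 M | 0.30 M | 0.30 M |
| partner | 0.90 M | 0.45 M | 0.900 M |
| free catalyst | 7.5 mM | 7.5 mM | 7.5 mM |
| remark | the very flask that is asked about, followed so far | run made earlier |  |

- larch (time / h: left-handed product / %, left-handed substrate / %): 0.500: 1.9, 48.3; 0.833: 1.8, 47.1; 1.33: 3.0, 45.2; 2.00: 4.5, 43.2; 4.00: 8.4, 41.0; 6.00: 11.2, 38.0
- alder (time / h: left-handed product / %, left-handed substrate / %): 2.00: 2.4, 45.5; 4.00: 4.2, 43.8; 6.00: 6.3, 42.0; 8.00: 6.6, 42.0; 10.0: 7.3, 41.9; 12.0: 8.0, 41.2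

(each reading ± 0.5 percentage points)

- free catalyst is single-handed; left-handed substrate and right-handed substrate are mirror images of each other, charged as a racemate, each of them at the stated concentration
- no earlier run changes the charge of free catalyst; that part of a forecast is a guess
- what is bound to the catalyst counts as converted

- apparent order in partner when 5.0% of the left-handed substrate and right-handed substrate together are converted (percent change of the rate of making left-handed product for one percent more partner charged)
- apparent order in free catalyst when 5.0% of the left-handed substrate and right-handed substrate together are converted (percent change of the rate of making left-handed product for one percent more free catalyst charged)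
- factor on the rate of making left-handed product when 5.0% of the left-handed substrate and right-handed substrate together are converted if partner is charged twice over

Partner was the first setting I could turn. By hand, I compared the runs: at 4.00 h the larch run held 2.00 times the left-handed product of the alder run, on 2.00 times the partner, so I let the plateau scale with c(partner). For a curve closing exponentially on a plateau, two readings at equal steps give that plateau: the earlier squared, over its double less the later. The alder readings at 6.00 h and 12.0 h thus gave 8.63%, a reading whose scatter, carried through that formula, came to about twice the 0.5 percentage points of a single reading. The reach read 0.115: moles of left-handed product at the stall per mole of partner charged. For the larch flask that meant a plateau of 17.3%, and both this plateau and the reach kept the relative scatter of the alder plateau.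

On such a curve the rate is a constant times plateau less product, so dividing one rate by another removes time. I took the catalyst charge as bound, 1.25% of the substrates, which left 3.75% as product at 5.0% converted. My order in partner was then 1.28, and doubling partner gave a factor of 2.28.

Free catalyst was the second setting, and no run turned it, so this was a guess. If the plateau grew with catalyst and so did the bound share, the order was 1.37.

The forecast differed slightly from my figures: 1.25 (0.95 to 1.55) in partner, 1.3 (1 to 1.6) in catalyst, and 2.25 (1.8 to 2.8) on doubling. Its grounds were: “The slowdown tracks time, not product.” The flask gave 1.2, 1.3 and 2.06, inside those ranges.

    free catalyst + left-handed substrate ⇌ catalyst intermediate A (K = 63.0 /M, k = 3.20 /M/min)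
    free catalyst + right-handed substrate ⇌ catalyst intermediate B (K = 4.40 /M, k = 3.60 /M/min)
    partner + catalyst intermediate A → free catalyst + left-handed product (k = 0.0570 /M/min)
    partner + catalyst intermediate B → free catalyst + right-handed product (k = 0.00100 /M/min)
    partner → decomposed reagent (k = 0.00280 /min)

At 3.65 h partner was lost to decomposed reagent 8.0 times faster than it was used with catalyst intermediate A to make left-handed product, and at 30.0 h that ratio was 7.8, which puts about 0.111 of the partner into that product, beside the reach of 0.115 read from the alder run. Carried to the flask, the reach gave 17.3% as left-handed product, and at 30.0 h the flask held 16.5%, with 0.34% left of the partner, its limiting reagent.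

The numbers in the tables were computed with constants of no real substance, noise included.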